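The numbers in the tables are simulated with constants of no real substance, noise included.

5 questions stood before me, and I turned them round: what would have to be true of the numbers for green not to lead, or for the flasks to come out alike?

all flasks: substrate 0.94 M; first nucleophile 0.893 M
- south: second nucleophile 1.4 M; temperature −5 °C; run made earlier
- north-east: second nucleophile 2.1 M; temperature 38 °C; run made earlier
- amber: second nucleophile 2.82 M; temperature 25 °C; time 3.0 d
- ochre: second nucleophile 2.82 M; temperature 75 °C; time 3.0 d
- green: second nucleophile 2.82 M; temperature 0 °C; time 3.0 d
- blue: second nucleophile 2.82 M; temperature 50 °C; time 3.0 d

south run (percent of the substrate charged)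

| time / d | target / % | other capture product / % |
|---|---|---|
| 0.833 | 1.4 | 0.2 |
| 2.00 | 0.9 | 0.5 |
| 4.00 | 1.8 | 2.0 |
| 6.00 | 1.8 | 1.6 |
| 8.00 | 2.7 | 2.0 |
| 12.0 | 3.0 | 3.7 |

north-east run (percent of the substrate charged)

| time / h | target / % | other capture product / % |
|---|---|---|
| 5.00 | 17.0 | 38.2 |
| 10.0 | 18.6 | 46.0 |
| 15.0 | 19.3 | 48.5 |
| 20.0 | 18.8 | 49.2 |
| 25.0 | 19.2 | 48.6 |
| 30.0 | 20.3 | 48.5 |

(standard deviation of a reading: 0.5 percentage points)

- the best flask by share of target in all that became target or other capture product or solvolysis product or side product; "all alike" if 1.5 percentage points covers them all (amber / ochre / green / blue / all alike)
- share of target in all that became target or other capture product or solvolysis product or side product, amber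
- share of target in all that became target or other capture product or solvolysis product or side product, ochre
- share of target in all that became target or other capture product or solvolysis product or side product, green
- share of target in all that became target or other capture product or solvolysis product or side product, blue

- percentages count the substrate that a species holds: one side product counts as two
- what may be going on: substrate -> intermediate; first nucleophile + intermediate -> target; second nucleophile + intermediate -> other capture product; intermediate -> solvolysis product; substrate + target -> side product; target -> over-reaction product
- the share counts what is present at the end, not what went on to other products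

I took the symmetric case as my zero. If the intermediate took both nucleophiles alike, mole for mole, target over other capture product would equal the charge ratio. 0.317 is that statistical ratio, first nucleophile over second nucleophile as charged, and amber, ochre, green and blue share it. Target over other capture product, divided by the charge ratio of its own run, gives what I called the tilt, the selectivity factor; 1 means no preference.

Summed over its readings, south read a tilt of 1.82 at −5 °C, a loose reading, since those small percentages scatter by 0.5 percentage points. North-east read 0.954 at 38 °C, about half of that. For the share of target in the two captures to come out alike in a cold and a warm flask, the tilt would have had to stay level between those temperatures, and these two readings were not level; the asked share counts solvolysis product and side product as well, so this tilt was one condition of green's lead and not the whole of it.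

My own reckoning used only the two captures. South's tilt taken to green gave target 36.5% of them, and north-east's tilt gave a warm flask 23.2%, a gap of 13 points against the margin of 1.5 points.

The forecast named green, with amber 15.5%, ochre 13.5%, green 30% and blue 15%, and expected green to have “almost no side-product loss”. Its green stood lower than my capture share, which counts neither solvolysis product nor side product.

    substrate → intermediate (k = 1.50 h⁻¹, Ea = 111 kJ mol⁻¹)
    first nucleophile + intermediate → target (k = 41.0 M⁻¹ h⁻¹, Ea = 57.0 kJ mol⁻¹)
    second nucleophile + intermediate → other capture product (k = 39.0 M⁻¹ h⁻¹, Ea = 62.0 kJ mol⁻¹)
    intermediate → solvolysis product (k = 50.0 h⁻¹, Ea = 83.0 kJ mol⁻¹)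
    substrate + target → side product (k = 0.340 M⁻¹ h⁻¹, Ea = 76.0 kJ mol⁻¹)
    target → over-reaction product (k = 7.20 × 10⁻⁵ h⁻¹, Ea = 117 kJ mol⁻¹)
    (constants at 50 °C)

Green gave 27.3%, against amber 16.5%, blue 16.0% and ochre 11.7%. Green still held 94% of its substrate at 3.00 d, and the forecast's green figure would have failed on a longer run, for at 30.0 d the share in green is 16.8%. Measured against the statistical ratio, the tilt at the end was 1.39 in green and 0.790 in ochre. The neighbour of ochre charged with 0.36 M of first nucleophile, its ratio scaled to that charge, stood at 0.790.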